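**Plan**
- Retrosynthesis: cut the seven O–CH3 bonds first, then the C3–C4 bond of ring C, which turns ring C back into a 4-aryloxy-6-(methoxymethyl)-2-pyrone. Next cut the pyrone C4–O bond to the ring B phenol, and last the ring A–O–ring B ether bond, with the ring B phenol oxygen traced back to a formyl group.
- Forward: the pyrone ring is built from methyl acetoacetate dianion and methyl methoxyacetate. Rings A and B are bought as arenes and joined by Ullmann coupling, and the ring B aldehyde is turned into the phenol. The phenol is attached to pyrone C4, ring C arises last by recyclisation of the pyrone, and demethylation ends the route.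
- Enabling feature: ring C carries oxygen at C1 (ether), C3, C4 and C5. The meta-related oxygens at C1, C3 and C5 are those of pyrone C4, C2 (lactone carbonyl) and C6, and C4 with its oxygen is the methoxymethyl carbon. One C–C bond (ring C C3–C4) therefore converts the pyrone into the arene.
- Stereochemistry: the target has no stereocentre and no stereogenic double bond. The only geometric element on the way, the enol ether double bond of the ring-opened ester, is inherited from the pyrone ring.

Key step: step 8

Assumption: 2,4,6-trimethoxyphenol and 5-bromo-1,2,3-trimethoxybenzene are taken as catalogue chemicals; phenols and enols are written as neutral compounds although they react as their salts.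

Step 1
Reactants: 1 methyl acetoacetate; 2 methyl methoxyacetate
Product: 3 methyl 6-methoxy-3,5-dioxohexanoate
Conditions: 1 (2 equiv), NaH, THF, 0 °C; n-BuLi, 0 °C; 2 (1 equiv), 0 °C to rt; aq. HCl
Reagents that add atoms: none
Why: The dianion of a β-keto ester reacts at its terminal carbon with an ester in a Claisen-type γ-acylation, and the excess of dianion absorbs the proton of the more acidic diketo ester product.

Step 2
Reactants: 3 methyl 6-methoxy-3,5-dioxohexanoate
Product: 4 4-hydroxy-6-(methoxymethyl)-2H-pyran-2-one
Conditions: DBU (1.2 equiv), PhMe, reflux; aq. HCl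
Reagents that add atoms: none
Why: Base-mediated lactonisation, in which the enol oxygen of the 5-ketone acylates the ester in a 6-exo-trig closure, is the standard route from 3,5-dioxo esters to 4-hydroxy-2-pyrones.

Step 3
Reactants: 4 4-hydroxy-6-(methoxymethyl)-2H-pyran-2-one
Product: 5 4-bromo-6-(methoxymethyl)-2H-pyran-2-one
Conditions: Bu4NBr, P2O5, PhMe, 100 °C
Reagents that add atoms: tetrabutylammonium bromide, CCCC[N+](CCCC)(CCCC)CCCC.[Br-]
Why: Deoxybromination of a vinylogous acid: P2O5 converts the 4-hydroxyl into a phosphate that bromide displaces by addition–elimination, as established for 4-hydroxy-6-methyl-2-pyrone.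

Step 4
Reactants: 6 5-bromo-1,2,3-trimethoxybenzene
Product: 7 6-bromo-2,3,4-trimethoxybenzaldehyde
Conditions: Cl2CHOMe, TiCl4, CH2Cl2, 0 °C to rt; H2O
Reagents that add atoms: dichloromethyl methyl ether, COC(Cl)Cl; water, O
Why: Rieche formylation should give a single aldehyde because the two free ring positions are equivalent and each lies ortho and para to a methoxy group.

Step 5
Reactants: 7 6-bromo-2,3,4-trimethoxybenzaldehyde; 8 2,4,6-trimethoxyphenol
Product: 9 2,3,4-trimethoxy-6-(2,4,6-trimethoxyphenoxy)benzaldehyde
Conditions: CuI (10 mol %), picolinic acid (20 mol %), K3PO4, DMSO, 90 °C, Ar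
Reagents that add atoms: none
Why: Ullmann diaryl ether synthesis with a ligand system suited to di-ortho-substituted phenols should work here because the ortho-formyl group assists copper insertion into the C–Br bond and the ligand has no N–H that could condense with the aldehyde.

Step 6
Reactants: 9 2,3,4-trimethoxy-6-(2,4,6-trimethoxyphenoxy)benzaldehyde
Product: 11 2,3,4-trimethoxy-6-(2,4,6-trimethoxyphenoxy)phenol, via aryl formate 10 (not isolated)
Conditions: mCPBA (1.2 equiv), CH2Cl2, 0 °C to rt; then K2CO3 (cat.), MeOH, rt
Reagents that add atoms: 3-chloroperbenzoic acid (mCPBA), OOC(=O)c1cccc(Cl)c1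
Why: Baeyer–Villiger (Dakin-type) oxidation, in which the electron-rich, di-ortho-oxygenated aryl group migrates in preference to hydrogen, gives the formate, and mild methanolysis then frees the phenol.

Step 7
Reactants: 11 2,3,4-trimethoxy-6-(2,4,6-trimethoxyphenoxy)phenol; 5 4-bromo-6-(methoxymethyl)-2H-pyran-2-one
Product: 12 6-(methoxymethyl)-4-[2,3,4-trimethoxy-6-(2,4,6-trimethoxyphenoxy)phenoxy]-2H-pyran-2-one
Conditions: K2CO3, MeCN, 50 °C
Reagents that add atoms: none
Why: Vinylic nucleophilic substitution by addition–elimination of the phenoxide at C4 of the 4-bromo-2-pyrone, a vinylogous acyl bromide, is known for 4-halo-2-pyrones and 4-halocoumarins with phenols and needs no metal despite the hindered ring B oxygen.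

Step 8
Reactants: 12 6-(methoxymethyl)-4-[2,3,4-trimethoxy-6-(2,4,6-trimethoxyphenoxy)phenoxy]-2H-pyran-2-one
Product: 14 2-methoxy-5-[2,3,4-trimethoxy-6-(2,4,6-trimethoxyphenoxy)phenoxy]benzene-1,3-diol, via open-chain keto ester 13 (not isolated)
Conditions: Mg(OMe)2 (4 equiv), MeOH, reflux then 110 °C (sealed tube), Ar; aq. HCl
Reagents that add atoms: none
Why: Proposed new method: methoxide adds to the lactone carbonyl (pyrone C2) and the ring opens to the magnesium dienolate of keto ester 13, whose ester and ketone arms stay cis across the enol ether double bond inherited from the ring; a proton shift then gives the chelated enolate at the methoxy-bearing carbon, which attacks the ester carbonyl, methoxide leaves and the cyclohexenedione tautomerises to the resorcinol, so the methanol taken up is returned and 14 is an isomer of 12. The closest known reaction types are the alkoxide-induced recyclisation of 4-methoxy-6-methyl-2-pyrone to 5-methoxyresorcinol and the Claisen cyclisation of 3,5-dioxo and 3,5,7-trioxo esters to phloroglucinols; neither has been shown with a 4-aryloxy group or with an oxygen-bearing nucleophilic carbon. Ring C closes in a 6-(enolexo)-exo-trig Claisen (Dieckmann-type) mode and no stereocentre is formed. The step needs carbon acylation through the side-chain carbon to win over reclosure to the pyrone and over addition–elimination of methoxide at the aryloxy-bearing carbon. Reclosure is reversible and only returns 12, the fast opening stores the substrate as a dienolate anion in which the aryloxy-bearing carbon is no longer electrophilic, the di-ortho-substituted ring B shields that carbon, and the magnesium ion binds the ketone oxygen and the side-chain methoxy oxygen in a five-membered chelate that favours enolisation toward the carbon which the methoxy group also acidifies. Aromatisation to the bis-phenoxide should make the carbon–carbon closure irreversible.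

Step 9
Reactants: 14 2-methoxy-5-[2,3,4-trimethoxy-6-(2,4,6-trimethoxyphenoxy)phenoxy]benzene-1,3-diol
Product: 15 5-[2,3,4-trihydroxy-6-(2,4,6-trihydroxyphenoxy)phenoxy]benzene-1,2,3-triol
Conditions: BBr3 (12 equiv), CH2Cl2, −78 °C to rt, Ar; H2O, 0 °C
Reagents that add atoms: none
Why: Exhaustive aryl methyl ether cleavage by BBr3 (boron–oxygen complexation, then bromide attack on the methyl carbon) should remove all seven methyl groups while the diaryl ether bonds, which offer no alkyl carbon, survive; the air-sensitive polyphenol is worked up under argon.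

**Compound list**
1 | methyl acetoacetate | COC(=O)CC(C)=O | starting material
2 | methyl methoxyacetate | COCC(=O)OC | starting material
3 | methyl 6-methoxy-3,5-dioxohexanoate | COCC(=O)CC(=O)CC(=O)OC | intermediate
4 | 4-hydroxy-6-(methoxymethyl)-2H-pyran-2-one | COCC1=CC(O)=CC(=O)O1 | intermediate
5 | 4-bromo-6-(methoxymethyl)-2H-pyran-2-one | COCC1=CC(Br)=CC(=O)O1 | intermediate
6 | 5-bromo-1,2,3-trimethoxybenzene | COc1cc(Br)cc(OC)c1OC | starting material
7 | 6-bromo-2,3,4-trimethoxybenzaldehyde | COc1cc(Br)c(C=O)c(OC)c1OC | intermediate
8 | 2,4,6-trimethoxyphenol | COc1cc(OC)c(O)c(OC)c1 | starting material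
9 | 2,3,4-trimethoxy-6-(2,4,6-trimethoxyphenoxy)benzaldehyde | COc1cc(OC)c(Oc2cc(OC)c(OC)c(OC)c2C=O)c(OC)c1 | intermediate
10 | 2,3,4-trimethoxy-6-(2,4,6-trimethoxyphenoxy)phenyl formate (not isolated) | COc1cc(OC)c(Oc2cc(OC)c(OC)c(OC)c2OC=O)c(OC)c1 | intermediate
11 | 2,3,4-trimethoxy-6-(2,4,6-trimethoxyphenoxy)phenol | COc1cc(OC)c(Oc2cc(OC)c(OC)c(OC)c2O)c(OC)c1 | intermediate
12 | 6-(methoxymethyl)-4-[2,3,4-trimethoxy-6-(2,4,6-trimethoxyphenoxy)phenoxy]-2H-pyran-2-one | COCC1=CC(Oc2c(OC)c(OC)c(OC)cc2Oc2c(OC)cc(OC)cc2OC)=CC(=O)O1 | intermediate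
13 | methyl (2E)-6-methoxy-5-oxo-3-[2,3,4-trimethoxy-6-(2,4,6-trimethoxyphenoxy)phenoxy]hex-2-enoate (ester and ketone arms cis; not isolated) | COC(=O)/C=C(\CC(=O)COC)Oc1c(OC)c(OC)c(OC)cc1Oc1c(OC)cc(OC)cc1OC | intermediate
14 | 2-methoxy-5-[2,3,4-trimethoxy-6-(2,4,6-trimethoxyphenoxy)phenoxy]benzene-1,3-diol | COc1c(O)cc(Oc2c(OC)c(OC)c(OC)cc2Oc2c(OC)cc(OC)cc2OC)cc1O | intermediate
15 | 5-[2,3,4-trihydroxy-6-(2,4,6-trihydroxyphenoxy)phenoxy]benzene-1,2,3-triol | Oc1cc(O)c(Oc2cc(O)c(O)c(O)c2Oc2cc(O)c(O)c(O)c2)c(O)c1 | target

**Step count**
Total step count: 9. Longest linear sequence: 6 steps (steps 4, 5, 6, 7, 8, 9 from 6; equally steps 1, 2, 3, 7, 8, 9 from 1).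

**Steps most likely to fail**

Step 8 (proposed new method). Methoxide may displace the ring A–ring B aryloxide by addition–elimination, or the substrate may stall at the ring-opened dienolate and return to the pyrone, instead of undergoing carbon acylation. The fallback sets out from phenol 11 and comes back to the route at 15. Ring C is then bought and not built: 11 is coupled with 5-bromo-1,2,3-trimethoxybenzene 6 in an Ullmann ether synthesis (CuI, picolinic acid, K3PO4, DMSO, 100 °C). This should give 1,2,3-trimethoxy-5-[2,3,4-trimethoxy-6-(2,4,6-trimethoxyphenoxy)phenoxy]benzene F1. BBr3 in CH2Cl2 then cleaves its nine methyl ethers to give 15.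

Step 5. The coupling of the di-ortho-substituted, electron-rich phenoxide may be slow, so that hydrodebromination of 7 and air oxidation of the phenoxide take over. The fallback sets out from phenol 8 and comes back at aldehyde 9, replacing copper catalysis by an uncatalysed nucleophilic aromatic substitution. Purchased 5-fluoro-1,2,3-trimethoxybenzene F2 is formylated under the conditions of step 4 to 6-fluoro-2,3,4-trimethoxybenzaldehyde F3. The phenoxide of 8 then displaces the fluoride ortho to the formyl group through a Meisenheimer adduct (K2CO3, DMSO, 120 °C) to give 9.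

Step 6. The peracid may oxidise the phloroglucinol-type ring A in competition with aryl migration. The fallback sets out from bromoaldehyde 7 and comes back at phenol 11; the oxidation is done before ring A is present. Baeyer–Villiger oxidation of 7 with mCPBA gives 6-bromo-2,3,4-trimethoxyphenyl formate F4, and methanolysis gives 6-bromo-2,3,4-trimethoxyphenol F5. Benzylation (BnBr, K2CO3, DMF) gives 2-(benzyloxy)-1-bromo-3,4,5-trimethoxybenzene F6. Ullmann coupling of F6 with 8 (CuI, picolinic acid, K3PO4, DMSO, 110 °C) gives 2-(benzyloxy)-3,4,5-trimethoxy-1-(2,4,6-trimethoxyphenoxy)benzene F7. Hydrogenolysis (H2, Pd/C, EtOAc) then frees 11.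

**Further compounds**
F1 | step 8 | 1,2,3-trimethoxy-5-[2,3,4-trimethoxy-6-(2,4,6-trimethoxyphenoxy)phenoxy]benzene | COc1cc(Oc2c(OC)c(OC)c(OC)cc2Oc2c(OC)cc(OC)cc2OC)cc(OC)c1OC
F2 | step 5 | 5-fluoro-1,2,3-trimethoxybenzene | COc1cc(F)cc(OC)c1OC
F3 | step 5 | 6-fluoro-2,3,4-trimethoxybenzaldehyde | COc1cc(F)c(C=O)c(OC)c1OC
F4 | step 6 | 6-bromo-2,3,4-trimethoxyphenyl formate | COc1cc(Br)c(OC=O)c(OC)c1OC
F5 | step 6 | 6-bromo-2,3,4-trimethoxyphenol | COc1cc(Br)c(O)c(OC)c1OC
F6 | step 6 | 2-(benzyloxy)-1-bromo-3,4,5-trimethoxybenzene | COc1cc(Br)c(OCc2ccccc2)c(OC)c1OC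
F7 | step 6 | 2-(benzyloxy)-3,4,5-trimethoxy-1-(2,4,6-trimethoxyphenoxy)benzene | COc1cc(OC)c(Oc2cc(OC)c(OC)c(OC)c2OCc2ccccc2)c(OC)c1
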